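**Retrosynthetic overview**
1. 13 ⇐ 12 (cleavage of the aryl mesylate) ⇐ aryl iodide 4 + cis-epoxide 11 by palladium/norbornene annulation, which forms C3a–C3 (ortho alkylation by epoxide carbon C3, with inversion) and C7a–O1 (ipso etherification by the epoxide oxygen).
2. Feature used: in the 2,3-dihydrobenzofuran (O1, C2, C3, C3a, C7a fused to benzo ring A) O1 and C3 are bound to the neighbouring ring A carbons C7a and C3a, and C7, on the other side of C7a, already carries OMe. This is the pattern left when an O–C2–C3 unit is added across the ipso and the one free ortho carbon of an aryl iodide.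
3. 11 ⇐ Z-alkene 10 (catalytic asymmetric epoxidation sets C2 and C3) ⇐ Z-allylic alcohol 9 + eugenol 1 (Mitsunobu) ⇐ alkynol 8 (semihydrogenation) ⇐ aryl iodide 6 + propargyl alcohol 7 (Sonogashira); 6 ⇐ 4-iodo-2-methoxyphenol 5.
4. 4 ⇐ eugenol 1 via triflate 2 and pinacol boronate 3.
5. Ring order: ring A, ring B and the eugenyl ring are bought; the dihydrofuran ring is the only ring made, in step 9.

Key step: step 9

Remark: the facial sense of the (R,R)-(salen)MnCl catalyst toward 10 is assumed to be the one established for cis-β-alkylstyrenes (benzylic carbon becomes R); if analysis showed the opposite, the (S,S)-catalyst would be used.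

**Step 1**
Reactants: 1 eugenol
Product: 2 4-allyl-2-methoxyphenyl trifluoromethanesulfonate
Conditions: Tf2O, pyridine, CH2Cl2, 0 °C
Reagents that add atoms: trifluoromethanesulfonic anhydride, O=S(=O)(OS(=O)(=O)C(F)(F)F)C(F)(F)F
Why: O-sulfonylation of the phenol, the only nucleophilic site of eugenol at 0 °C.

**Step 2**
Reactants: 2 4-allyl-2-methoxyphenyl trifluoromethanesulfonate
Product: 3 2-(4-allyl-2-methoxyphenyl)-4,4,5,5-tetramethyl-1,3,2-dioxaborolane
Conditions: B2pin2, Pd(dppf)Cl2 (3 mol %), KOAc, 1,4-dioxane, 80 °C
Reagents that add atoms: bis(pinacolato)diboron, CC1(C)OB(OC1(C)C)B1OC(C)(C)C(C)(C)O1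
Why: Miyaura borylation of an aryl triflate, in which KOAc mediates transmetalation without triggering Suzuki coupling and the unconjugated allyl group should be inert.

**Step 3**
Reactants: 3 2-(4-allyl-2-methoxyphenyl)-4,4,5,5-tetramethyl-1,3,2-dioxaborolane
Product: 4 4-allyl-1-iodo-2-methoxybenzene
Conditions: CuI (10 mol %), 1,10-phenanthroline (20 mol %), KI (1.5 equiv), MeOH/H2O 4:1, air, 80 °C
Reagents that add atoms: potassium iodide, [K+].[I-]
Why: copper-mediated ipso-iododeboronation (boron-to-copper transmetalation, aerobic oxidation, C–I reductive elimination) uses nucleophilic iodide, so the allyl group is spared where electrophilic iodine sources would attack it.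

**Step 4**
Reactants: 5 4-iodo-2-methoxyphenol
Product: 6 4-iodo-2-methoxyphenyl methanesulfonate
Conditions: MsCl, Et3N, CH2Cl2, 0 °C
Reagents that add atoms: methanesulfonyl chloride, CS(=O)(=O)Cl
Why: O-sulfonylation of the phenol installs a base-cleavable, electron-withdrawing protecting group that is inert to the later palladium steps.

**Step 5**
Reactants: 6 4-iodo-2-methoxyphenyl methanesulfonate; 7 propargyl alcohol
Product: 8 4-(3-hydroxyprop-1-yn-1-yl)-2-methoxyphenyl methanesulfonate
Conditions: Pd(PPh3)2Cl2 (2 mol %), CuI (4 mol %), Et3N, THF, rt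
Reagents that add atoms: none
Why: Sonogashira coupling, in which the aryl iodide reacts at room temperature while the aryl mesylate and the free propargylic hydroxyl are tolerated.

**Step 6**
Reactants: 8 4-(3-hydroxyprop-1-yn-1-yl)-2-methoxyphenyl methanesulfonate
Product: 9 (Z)-4-(3-hydroxyprop-1-en-1-yl)-2-methoxyphenyl methanesulfonate
Conditions: H2 (1 atm), Pd/CaCO3 poisoned with Pb(OAc)2 (Lindlar catalyst), quinoline, EtOAc, rt, stopped after 1 equiv H2
Reagents that add atoms: none
Why: Lindlar semihydrogenation delivers both hydrogens to one face of the adsorbed alkyne and so gives the Z-alkene; it is run before any allyl group is present in this fragment.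

**Step 7**
Reactants: 9 (Z)-4-(3-hydroxyprop-1-en-1-yl)-2-methoxyphenyl methanesulfonate; 1 eugenol
Product: 10 (Z)-4-[3-(4-allyl-2-methoxyphenoxy)prop-1-en-1-yl]-2-methoxyphenyl methanesulfonate
Conditions: PPh3, DIAD, THF, 0 °C to rt
Reagents that add atoms: none
Why: Mitsunobu etherification, in which the eugenolate displaces the primary allylic alkoxyphosphonium in an SN2 sense at the unhindered CH2, so the Z geometry should be kept.

**Step 8**
Reactants: 10 (Z)-4-[3-(4-allyl-2-methoxyphenoxy)prop-1-en-1-yl]-2-methoxyphenyl methanesulfonate
Product: 11 4-{(2R,3S)-3-[(4-allyl-2-methoxyphenoxy)methyl]oxiran-2-yl}-2-methoxyphenyl methanesulfonate (cis-epoxide)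
Conditions: (R,R)-(salen)MnCl [(R,R)-N,N′-bis(3,5-di-tert-butylsalicylidene)-1,2-cyclohexanediaminomanganese chloride] (5 mol %), 4-phenylpyridine N-oxide (20 mol %), aq NaOCl (pH 11.3), CH2Cl2, 0 °C
Reagents that add atoms: sodium hypochlorite, [Na+].[O-]Cl
Why: Jacobsen–Katsuki epoxidation, in which the oxomanganese salen species attacks the conjugated cis-alkene much faster than the isolated allyl group and the catalyst's face selectivity (side-on approach, as for cis-β-methylstyrene) sets both stereocentres as the cis-(2R,3S)-epoxide.

**Step 9**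
Reactants: 4 4-allyl-1-iodo-2-methoxybenzene; 11 cis-epoxide
Product: 12 4-{(2S,3R)-5-allyl-3-[(4-allyl-2-methoxyphenoxy)methyl]-7-methoxy-2,3-dihydro-1-benzofuran-2-yl}-2-methoxyphenyl methanesulfonate
Conditions: Pd(OAc)2 (10 mol %), XPhos (20 mol %), potassium 5-norbornene-2-carboxylate (50 mol %), K2CO3 (2 equiv), NMP, 70 °C; 11 (1.3 equiv), 4 added slowly
Reagents that add atoms: none
Why: Proposed new method: zerovalent palladium adds the C–I bond of 4, the norbornene inserts and the only free ortho C–H (C3a) is palladated to an aryl–norbornyl palladacycle of divalent palladium, which opens the potassium-activated epoxide by backside SN2 attack at C3 (formally reaching tetravalent palladium); aryl–alkyl reductive elimination then forms C3a–C3, the now doubly ortho-substituted aryl expels norbornene, and the tethered C2 alkoxide binds divalent palladium and closes the ring by C7a–O1 reductive elimination. The closest known reaction type is the palladium/norbornene (Catellani) annulation of aryl iodides with terminal epoxides to 2,3-dihydrobenzofurans; new here is opening at a secondary carbon of a 1,2-disubstituted epoxide. The dihydrofuran ring closes by intramolecular C–O reductive elimination from a six-membered aryl(alkoxo)palladium chelate, that is, a 5-exo-type attack of the alkoxide oxygen on the ipso carbon. No stereocentre is created: C3 is inverted by the SN2 opening (the reductive elimination retains), C2 keeps its C–O bond, and so the cis-(2R,3S)-epoxide maps onto the trans-(2S,3R) ring. The step needs attack at C3 and not at benzylic C2: the CH2OAr arm is the smaller substituent for the bulky palladacycle, which follows sterics in the terminal-epoxide cases, and the sulfonate makes ring B too electron-poor for benzylic ionisation or Meinwald rearrangement. The OMe on C7 is the ortho substituent that limits alkylation to one site and drives norbornene extrusion, and the strained norbornene should outcompete the unactivated allyl groups for insertion.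

**Step 10**
Reactants: 12 mesylate of the target
Product: 13 4-{(2S,3R)-5-allyl-3-[(4-allyl-2-methoxyphenoxy)methyl]-7-methoxy-2,3-dihydro-1-benzofuran-2-yl}-2-methoxyphenol (target)
Conditions: KOH, MeOH/THF/H2O, 60 °C; then aq HCl to pH 5
Reagents that add atoms: none
Why: hydroxide-induced cleavage of the aryl methanesulfonate at sulfur frees the phenol, while the ethers, the allyl groups and the two non-acidic ring stereocentres should be untouched at this temperature.

**Compound list**
1 | eugenol | C=CCc1ccc(O)c(OC)c1 | starting material
2 | 4-allyl-2-methoxyphenyl trifluoromethanesulfonate | C=CCc1ccc(OS(=O)(=O)C(F)(F)F)c(OC)c1 | intermediate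
3 | 2-(4-allyl-2-methoxyphenyl)-4,4,5,5-tetramethyl-1,3,2-dioxaborolane | C=CCc1ccc(B2OC(C)(C)C(C)(C)O2)c(OC)c1 | intermediate
4 | 4-allyl-1-iodo-2-methoxybenzene | C=CCc1ccc(I)c(OC)c1 | intermediate
5 | 4-iodo-2-methoxyphenol | COc1cc(I)ccc1O | starting material
6 | 4-iodo-2-methoxyphenyl methanesulfonate | COc1cc(I)ccc1OS(C)(=O)=O | intermediate
7 | propargyl alcohol | C#CCO | starting material
8 | 4-(3-hydroxyprop-1-yn-1-yl)-2-methoxyphenyl methanesulfonate | COc1cc(C#CCO)ccc1OS(C)(=O)=O | intermediate
9 | (Z)-4-(3-hydroxyprop-1-en-1-yl)-2-methoxyphenyl methanesulfonate | COc1cc(/C=C\CO)ccc1OS(C)(=O)=O | intermediate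
10 | (Z)-4-[3-(4-allyl-2-methoxyphenoxy)prop-1-en-1-yl]-2-methoxyphenyl methanesulfonate | C=CCc1ccc(OC/C=C\c2ccc(OS(C)(=O)=O)c(OC)c2)c(OC)c1 | intermediate
11 | 4-{(2R,3S)-3-[(4-allyl-2-methoxyphenoxy)methyl]oxiran-2-yl}-2-methoxyphenyl methanesulfonate | C=CCc1ccc(OC[C@@H]2O[C@@H]2c2ccc(OS(C)(=O)=O)c(OC)c2)c(OC)c1 | intermediate
12 | 4-{(2S,3R)-5-allyl-3-[(4-allyl-2-methoxyphenoxy)methyl]-7-methoxy-2,3-dihydro-1-benzofuran-2-yl}-2-methoxyphenyl methanesulfonate | C=CCc1ccc(OC[C@H]2c3cc(CC=C)cc(OC)c3O[C@@H]2c2ccc(OS(C)(=O)=O)c(OC)c2)c(OC)c1 | intermediate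
13 | 4-{(2S,3R)-5-allyl-3-[(4-allyl-2-methoxyphenoxy)methyl]-7-methoxy-2,3-dihydro-1-benzofuran-2-yl}-2-methoxyphenol | C=CCc1ccc(OC[C@H]2c3cc(CC=C)cc(OC)c3O[C@@H]2c2ccc(O)c(OC)c2)c(OC)c1 | target

**Step count**
Total: 10 steps. Longest linear sequence: 7 steps (5 → 6 → 8 → 9 → 10 → 11 → 12 → 13); the aryl iodide 4 is made in 3 steps on a side branch.

**Steps most likely to fail**

Step 9 (proposed new method). Several processes could defeat it:
- the palladacycle may be too slow at a secondary epoxide carbon, so that aryl–aryl coupling of 4 or norbornene-retaining by-products take over;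
- the palladacycle may attack benzylic C2, giving the regioisomeric ring;
- palladium or potassium ions may isomerise the epoxide to a carbonyl compound;
- the allyl groups may undergo Heck insertion or double-bond migration.

The fallback uses known chemistry, sets out from 10 and 1 and comes back at 13. Cleavage of the mesylate of 10 with KOH in aqueous methanol gives (Z)-4-[3-(4-allyl-2-methoxyphenoxy)prop-1-en-1-yl]-2-methoxyphenol F1. Biomimetic oxidative β–5 cross-coupling of F1 with an excess of eugenol 1 (Ag2O, toluene/acetone, rt, dark) follows: the phenoxyl radical of F1 couples through its β-carbon with the free ortho carbon of the eugenol radical, and the phenol oxygen traps the quinone methide. This should give the racemic trans-dihydrobenzofuran F2 (13 together with its enantiomer). Preparative HPLC on a chiral stationary phase then gives 13. The sequence is not enantioselective and homo-coupling of F1 will cost material.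

Step 8. The stepwise radical pathway of the manganese oxidant may leak to the trans-epoxide, face selectivity may be incomplete, and the allyl group or the electron-rich eugenyl ring may be oxidised or chlorinated. The fallback sets out from 9 and comes back at 11. Sharpless asymmetric epoxidation of the Z-allylic alcohol 9 (Ti(OiPr)4, L-(+)-diisopropyl tartrate, tBuOOH, 4 Å molecular sieves, CH2Cl2, −20 °C) should give the cis-epoxy alcohol 2-methoxy-4-[(2R,3S)-3-(hydroxymethyl)oxiran-2-yl]phenyl methanesulfonate F3. Oxygen transfer is concerted, so the product stays cis, and the tartrate sets the face. Mitsunobu etherification of F3 with eugenol 1 (PPh3, DIAD, THF) then gives 11. The hydroxyl group directs the oxidant, so no allyl group is present to compete.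

Step 6. Over-hydrogenation to the saturated alcohol, hydrogenolysis of the allylic C–O bond or Z-to-E isomerisation on the catalyst surface may occur. The fallback sets out from 7 and 6 and comes back at 9. Hydroalumination of propargyl alcohol 7 with LiAlH4 in THF and quenching of the cyclic vinylalanate with Bu3SnOTf gives (Z)-3-(tributylstannyl)prop-2-en-1-ol F4. Stille coupling of F4 with aryl iodide 6 (Pd(PPh3)4, CuI, DMF, rt to 50 °C) proceeds with retention of alkene geometry and gives 9 without any hydrogenation.

**Further compounds**
F1 | step 9 | (Z)-4-[3-(4-allyl-2-methoxyphenoxy)prop-1-en-1-yl]-2-methoxyphenol | C=CCc1ccc(OC/C=C\c2ccc(O)c(OC)c2)c(OC)c1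
F2 | step 9 | racemic trans-dihydrobenzofuran (13 and its enantiomer, equal parts) | C=CCc1ccc(OC[C@H]2c3cc(CC=C)cc(OC)c3O[C@@H]2c2ccc(O)c(OC)c2)c(OC)c1.C=CCc1ccc(OC[C@@H]2c3cc(CC=C)cc(OC)c3O[C@H]2c2ccc(O)c(OC)c2)c(OC)c1
F3 | step 8 | 2-methoxy-4-[(2R,3S)-3-(hydroxymethyl)oxiran-2-yl]phenyl methanesulfonate | OC[C@@H]1O[C@@H]1c1ccc(OS(C)(=O)=O)c(OC)c1
F4 | step 6 | (Z)-3-(tributylstannyl)prop-2-en-1-ol | CCCC[Sn](CCCC)(CCCC)/C=C\CO
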